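**Assumption:** in steps 2 and 5 the sense of induction cannot be read from a simple mnemonic, so the catalyst antipode that gives the drawn configuration is meant. The route has not been run; selectivities are predictions.

## Retrosynthetic overview

1. The target comes from MeLi opening of an α-hydroxy-δ-bromolactone: the lactone C=O becomes the acetyl group, the O–CMe2 bond becomes the tertiary alcohol, and the side-chain C–Br is already set.
2. The ring CH comes from face-selective hydrogenation of a cyclohexene. The trans Br/Cl pair comes from a Shi epoxide of the methyl-bearing ring alkene (bromide with inversion, then chloride with bromine participation).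
3. The bromolactone comes from 6-endo bromolactonisation of a prenyl α-hydroxy acid bearing a 4-methylcyclohexa-1,4-dienyl group. That acid comes from Birch reduction of the fully assembled p-tolyl α-hydroxy acid.
4. The p-tolyl acid comes from toluene and ethyl chlorooxoacetate (Friedel–Crafts), catalytic asymmetric allylation of the keto ester, and cross-metathesis to prenyl.
5. Rings: the carbocycle is the toluene ring itself, dearomatised in step 4 and never closed. The only ring formed is the δ-lactone (step 5), opened again in step 10.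

## Route

Step 1
Reactants: 1 toluene; 2 ethyl chlorooxoacetate
Product: 3 ethyl 2-(4-methylphenyl)-2-oxoacetate
Conditions: AlCl3 (1.2 equiv), CH2Cl2, 0 °C to rt
Reagents that add atoms: none
Why: Friedel–Crafts acylation through the acyl chloride end of the oxalyl half-ester, para to the methyl group for steric reasons; no stereocentre is formed.

Step 2
Reactants: 3 ethyl 2-(4-methylphenyl)-2-oxoacetate; 4 allyltributylstannane
Product: 5 ethyl (2R)-2-hydroxy-2-(4-methylphenyl)pent-4-enoate
Conditions: In(OTf)3 (10 mol %), chiral pipecolic-acid-derived N,N'-dioxide ligand (10 mol %), 4 Å MS, CH2Cl2, 0 °C; aqueous work-up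
Reagents that add atoms: none
Why: chiral-Lewis-acid-catalysed enantioselective allylstannane addition (Keck-type allylation) to a two-point-bound α-keto ester, the ligand shielding one carbonyl face so that C2 is set as R.

Step 3
Reactants: 5 ethyl (2R)-2-hydroxy-2-(4-methylphenyl)pent-4-enoate; 6 2-methylbut-2-ene
Product: 7 ethyl (2R)-2-hydroxy-5-methyl-2-(4-methylphenyl)hex-4-enoate
Conditions: second-generation Grubbs catalyst RuCl2(=CHPh)(H2IMes)(PCy3) (5 mol %), 2-methylbut-2-ene/CH2Cl2, 40 °C
Reagents that add atoms: none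
Why: olefin cross-metathesis turns the allyl group into prenyl with loss of propene and leaves the carbinol centre untouched.

Step 4
Reactants: 7 ethyl (2R)-2-hydroxy-5-methyl-2-(4-methylphenyl)hex-4-enoate
Product: 9 (2R)-2-hydroxy-5-methyl-2-(4-methylcyclohexa-1,4-dien-1-yl)hex-4-enoic acid, via lithium carboxylate 8 (not isolated)
Conditions: LiOH·H2O, THF–H2O, rt; evaporate, PhMe azeotrope; Li, NH3(l), THF, t-BuOH, −78 °C; NH4Cl; aq. HCl to pH 3
Reagents that add atoms: lithium hydroxide, [Li+].[OH-]
Why: ester saponification then Birch reduction of the para-dialkylbenzene-type ring as its carboxylate/alkoxide dianion, which protects the benzylic C–O bond and gives the 1,4-diene with both substituents on sp2 carbons (as in the reduction of phenylglycine to dihydrophenylglycine); the isolated prenyl alkene and the stereocentre are not affected.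

Step 5
Reactants: 9 (2R)-2-hydroxy-5-methyl-2-(4-methylcyclohexa-1,4-dien-1-yl)hex-4-enoic acid
Product: 10 (3R,5R)-5-bromo-3-hydroxy-6,6-dimethyl-3-(4-methylcyclohexa-1,4-dien-1-yl)oxan-2-one
Conditions: TBCO (1.1 equiv), chiral BINOL-derived amidine–phenol bifunctional catalyst (10 mol %), PhMe–CH2Cl2, −50 °C, dark
Reagents that add atoms: 2,4,4,6-tetrabromocyclohexa-2,5-dien-1-one (TBCO), O=C1C(Br)=CC(Br)(Br)C=C1Br
Why: catalytic enantioselective 6-endo bromolactonisation, the carboxyl oxygen attacking the dimethyl-substituted carbon anti to the bromonium ion on the catalyst-selected alkene face (C5 = R); intramolecular capture makes the prenyl alkene react ahead of the two ring alkenes.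

Step 6
Reactants: 10 (3R,5R)-5-bromo-3-hydroxy-6,6-dimethyl-3-(4-methylcyclohexa-1,4-dien-1-yl)oxan-2-one
Product: 11 (3R,5R)-5-bromo-3-hydroxy-6,6-dimethyl-3-[(1R,6S)-6-methyl-7-oxabicyclo[4.1.0]hept-3-en-3-yl]oxan-2-one
Conditions: D-fructose-derived Shi ketone (0.3 equiv), Oxone (2KHSO5·KHSO4·K2SO4), K2CO3, Bu4NHSO4, MeCN–DMM–aq. borate buffer, 0 °C
Reagents that add atoms: potassium peroxymonosulfate (KHSO5), [K+].[O-]S(=O)(=O)OO
Why: Shi asymmetric epoxidation, the electrophilic dioxirane taking the electron-rich methyl-substituted alkene rather than the alkene next to the oxygenated quaternary carbon, and the spiro transition state of the D-fructose ketone giving the epoxide whose CH carbon is R (same sense as for 1-phenylcyclohexene).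

Step 7
Reactants: 11 (3R,5R)-5-bromo-3-hydroxy-6,6-dimethyl-3-[(1R,6S)-6-methyl-7-oxabicyclo[4.1.0]hept-3-en-3-yl]oxan-2-one
Product: 12 (3R,5R)-5-bromo-3-[(4S,5S)-5-bromo-4-hydroxy-4-methylcyclohex-1-en-1-yl]-3-hydroxy-6,6-dimethyloxan-2-one
Conditions: Li2NiBr4, THF, 0 °C to rt; pH 7 buffer
Reagents that add atoms: dilithium tetrabromonickelate (Li2NiBr4), [Li+].[Li+].[Ni+2].[Br-].[Br-].[Br-].[Br-]
Why: SN2 epoxide opening by soft bromide at the less hindered secondary carbon with inversion (C–Br becomes S) leaving the tertiary alcohol; because the carbon bearing the lactone is still sp2 the ring is not conformationally locked and trans-diaxial opening is unhindered.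

Step 8
Reactants: 12 (3R,5R)-5-bromo-3-[(4S,5S)-5-bromo-4-hydroxy-4-methylcyclohex-1-en-1-yl]-3-hydroxy-6,6-dimethyloxan-2-one
Product: 13 (3R,5R)-5-bromo-3-[(4S,5S)-5-bromo-4-chloro-4-methylcyclohex-1-en-1-yl]-3-hydroxy-6,6-dimethyloxan-2-one
Conditions: HCl (g), CH2Cl2, 0 °C
Reagents that add atoms: hydrogen chloride, Cl
Why: tertiary alcohol to chloride with neighbouring-group participation, the anti bromine forming a bromonium ion that chloride opens at the tertiary carbon (net retention, trans Br/Cl with Cl tertiary); the α-acyl tertiary alcohol on the lactone cannot ionise.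

Step 9
Reactants: 13 (3R,5R)-5-bromo-3-[(4S,5S)-5-bromo-4-chloro-4-methylcyclohex-1-en-1-yl]-3-hydroxy-6,6-dimethyloxan-2-one
Product: 14 (3R,5R)-5-bromo-3-[(1S,3S,4S)-3-bromo-4-chloro-4-methylcyclohexyl]-3-hydroxy-6,6-dimethyloxan-2-one
Conditions: [Ir(cod)(PCy3)(py)]PF6 (10 mol %), H2 (1 atm), CH2Cl2, 0 °C to rt
Reagents that add atoms: none
Why: hydroxyl-directed homogeneous hydrogenation (Crabtree's catalyst) from the ring face opposite the C–Br and the methyl group (the face carrying only chlorine, open in the half-chair with both halogens equatorial), which puts the lactone substituent cis to Br and sets the ring CH as S.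

Step 10
Reactants: 14 (3R,5R)-5-bromo-3-[(1S,3S,4S)-3-bromo-4-chloro-4-methylcyclohexyl]-3-hydroxy-6,6-dimethyloxan-2-one
Product: 16 (3R,5R)-5-bromo-3-[(1S,3S,4S)-3-bromo-4-chloro-4-methylcyclohexyl]-3,6-dihydroxy-6-methylheptan-2-one, via dilithium lactolate 15 (not isolated)
Conditions: MeLi (2.2 equiv), THF, −78 °C; AcOH, −78 °C to rt
Reagents that add atoms: methyllithium, [Li]C
Why: single addition of an organolithium to a lactone (the first equivalent deprotonates the OH), the lactolate being stable at −78 °C and opening on protonation to the methyl ketone and the free tertiary alcohol; no stereocentre is touched.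

## Compound list

1 | toluene | Cc1ccccc1 | starting material
2 | ethyl chlorooxoacetate | CCOC(=O)C(=O)Cl | starting material
3 | ethyl 2-(4-methylphenyl)-2-oxoacetate | CCOC(=O)C(=O)c1ccc(C)cc1 | intermediate
4 | allyltributylstannane | C=CC[Sn](CCCC)(CCCC)CCCC | starting material
5 | ethyl (2R)-2-hydroxy-2-(4-methylphenyl)pent-4-enoate | CCOC(=O)[C@@](O)(CC=C)c1ccc(C)cc1 | intermediate
6 | 2-methylbut-2-ene | CC=C(C)C | starting material
7 | ethyl (2R)-2-hydroxy-5-methyl-2-(4-methylphenyl)hex-4-enoate | CCOC(=O)[C@@](O)(CC=C(C)C)c1ccc(C)cc1 | intermediate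
8 | lithium (2R)-2-hydroxy-5-methyl-2-(4-methylphenyl)hex-4-enoate | [Li+].[O-]C(=O)[C@@](O)(CC=C(C)C)c1ccc(C)cc1 | intermediate
9 | (2R)-2-hydroxy-5-methyl-2-(4-methylcyclohexa-1,4-dien-1-yl)hex-4-enoic acid | OC(=O)[C@@](O)(CC=C(C)C)C1=CCC(C)=CC1 | intermediate
10 | (3R,5R)-5-bromo-3-hydroxy-6,6-dimethyl-3-(4-methylcyclohexa-1,4-dien-1-yl)oxan-2-one | O=C1[C@@](O)(C[C@@H](Br)C(C)(C)O1)C2=CCC(C)=CC2 | intermediate
11 | (3R,5R)-5-bromo-3-hydroxy-6,6-dimethyl-3-[(1R,6S)-6-methyl-7-oxabicyclo[4.1.0]hept-3-en-3-yl]oxan-2-one | O=C1[C@@](O)(C[C@@H](Br)C(C)(C)O1)C2=CC[C@]3(C)O[C@@H]3C2 | intermediate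
12 | (3R,5R)-5-bromo-3-[(4S,5S)-5-bromo-4-hydroxy-4-methylcyclohex-1-en-1-yl]-3-hydroxy-6,6-dimethyloxan-2-one | O=C1[C@@](O)(C[C@@H](Br)C(C)(C)O1)C2=CC[C@](C)(O)[C@@H](Br)C2 | intermediate
13 | (3R,5R)-5-bromo-3-[(4S,5S)-5-bromo-4-chloro-4-methylcyclohex-1-en-1-yl]-3-hydroxy-6,6-dimethyloxan-2-one | O=C1[C@@](O)(C[C@@H](Br)C(C)(C)O1)C2=CC[C@](C)(Cl)[C@@H](Br)C2 | intermediate
14 | (3R,5R)-5-bromo-3-[(1S,3S,4S)-3-bromo-4-chloro-4-methylcyclohexyl]-3-hydroxy-6,6-dimethyloxan-2-one | O=C1[C@@](O)(C[C@@H](Br)C(C)(C)O1)[C@H]2CC[C@](C)(Cl)[C@@H](Br)C2 | intermediate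
15 | dilithium (3R,5R)-5-bromo-3-[(1S,3S,4S)-3-bromo-4-chloro-4-methylcyclohexyl]-2,6,6-trimethyloxane-2,3-bis(olate), both C2 epimers | [Li+].[Li+].[O-]C1(C)[C@@]([O-])(C[C@@H](Br)C(C)(C)O1)[C@H]2CC[C@](C)(Cl)[C@@H](Br)C2 | intermediate
16 | (3R,5R)-5-bromo-3-[(1S,3S,4S)-3-bromo-4-chloro-4-methylcyclohexyl]-3,6-dihydroxy-6-methylheptan-2-one | CC(=O)[C@@](O)(C[C@@H](Br)C(C)(C)O)[C@H]1CC[C@](C)(Cl)[C@@H](Br)C1 | target

## Step count and risks

Total step count: 10. Longest linear sequence: 10 steps (toluene to 16).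

**Step 5 (bromolactonisation).** The C5 configuration rests on catalyst control over a small and uncertain substrate bias, and the skipped diene can be oxidised by the bromine source. Fallback, from 9 back to 10: drop catalyst control and cyclise 9 with NBS alone (CH2Cl2, −78 °C). Separate the two C5 epimers on silica and keep 10. Return the unwanted epimer, (3R,5S)-5-bromo-3-hydroxy-6,6-dimethyl-3-(4-methylcyclohexa-1,4-dien-1-yl)oxan-2-one F1, to acid 9 with Zn dust in AcOH/THF (reductive ring opening, the reversal of a halolactonisation). All material is thus funnelled to 10.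

**Step 8 (tertiary OH to Cl with retention).** Elimination of the tertiary alcohol, or bromide attack at the tertiary carbon in step 7, would undermine it. Fallback, from 11 back to 13: open epoxide 11 with anhydrous HBr (CH2Cl2, −78 °C) at the tertiary carbon to the regioisomeric bromohydrin (3R,5R)-5-bromo-3-[(4R,5R)-4-bromo-5-hydroxy-4-methylcyclohex-1-en-1-yl]-3-hydroxy-6,6-dimethyloxan-2-one F2. Then activate the secondary alcohol with SOCl2/pyridine (0 °C). The anti tertiary bromine displaces the chlorosulfite and chloride opens the same bromonium ion at the tertiary carbon (1,2-bromine shift), giving 13.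

**Step 9 (hydrogenation).** The facial selectivity is a steric prediction that the carbinol rotamer preference could oppose. Fallback, from 10 back to 14: set the ring CH first under catalyst control, then build the halides on the saturated ring.
- Hydrogenate the hydroxyl-bearing alkene of 10 with a chiral iridium N,P catalyst, [Ir(cod)(t-Bu-PHOX)][B(C6H3(CF3)2)4] (antipode for 1S), H2, CH2Cl2, one equivalent of H2. This gives (3R,5R)-5-bromo-3-hydroxy-6,6-dimethyl-3-[(1S)-4-methylcyclohex-3-en-1-yl]oxan-2-one F3.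
- Epoxidise with the same D-fructose-derived Shi ketone to (3R,5R)-5-bromo-3-hydroxy-6,6-dimethyl-3-[(1R,3S,6S)-6-methyl-7-oxabicyclo[4.1.0]heptan-3-yl]oxan-2-one F4.
- Open trans-diaxially with anhydrous HBr at the tertiary carbon to (3R,5R)-5-bromo-3-[(1S,3R,4R)-4-bromo-3-hydroxy-4-methylcyclohexyl]-3-hydroxy-6,6-dimethyloxan-2-one F5.
- Treat with SOCl2/pyridine; the 1,2-bromine shift with chloride capture at the tertiary carbon gives 14. On this locked ring chloride may instead attack the secondary carbon, which is why the main route halogenates before hydrogenating.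

## Further compounds

F1 | step 5 | (3R,5S)-5-bromo-3-hydroxy-6,6-dimethyl-3-(4-methylcyclohexa-1,4-dien-1-yl)oxan-2-one | O=C1[C@@](O)(C[C@H](Br)C(C)(C)O1)C2=CCC(C)=CC2
F2 | step 8 | (3R,5R)-5-bromo-3-[(4R,5R)-4-bromo-5-hydroxy-4-methylcyclohex-1-en-1-yl]-3-hydroxy-6,6-dimethyloxan-2-one | O=C1[C@@](O)(C[C@@H](Br)C(C)(C)O1)C2=CC[C@@](C)(Br)[C@H](O)C2
F3 | step 9 | (3R,5R)-5-bromo-3-hydroxy-6,6-dimethyl-3-[(1S)-4-methylcyclohex-3-en-1-yl]oxan-2-one | O=C1[C@@](O)(C[C@@H](Br)C(C)(C)O1)[C@H]2CCC(C)=CC2
F4 | step 9 | (3R,5R)-5-bromo-3-hydroxy-6,6-dimethyl-3-[(1R,3S,6S)-6-methyl-7-oxabicyclo[4.1.0]heptan-3-yl]oxan-2-one | O=C1[C@@](O)(C[C@@H](Br)C(C)(C)O1)[C@H]2CC[C@]3(C)O[C@@H]3C2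
F5 | step 9 | (3R,5R)-5-bromo-3-[(1S,3R,4R)-4-bromo-3-hydroxy-4-methylcyclohexyl]-3-hydroxy-6,6-dimethyloxan-2-one | O=C1[C@@](O)(C[C@@H](Br)C(C)(C)O1)[C@H]2CC[C@@](C)(Br)[C@H](O)C2
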